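In a one-step world your quick number is easy, and your hunch is that Monday's flask ends close to the west run.

the same everywhere: electrophile 1.9 M
- south: nucleophile 1 M; run made earlier
- west: nucleophile 2 M; run made earlier
- Monday's: nucleophile 1.90 M; time 40 min
- Sunday's: nucleophile 2.50 M; time 40 min

| run | time / min | electrophile / % | target / % |
|---|---|---|---|
| south | 4.00 | 64 | 15 |
| south | 10.0 | 54 | 7 |
| south | 20.0 | 50 | 5 |
| south | 30.0 | 46 | 2 |
| south | 40.0 | 44 | 2 |
| west | 4.00 | 39 | 37 |
| west | 10.0 | 28 | 22 |
| west | 20.0 | 15 | 12 |
| west | 30.0 | 15 | 11 |
| west | 40.0 | 11 | 8 |

(standard deviation of a reading: 1.5 percentage points)

* part of the electrophile that has reacted at the end, Monday's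
* part of the electrophile that has reacted at the end, Sunday's
* what raising the concentration of nucleophile from its lowest to its highest value here does to the part of the electrophile that has reacted (changes below 5 percentage points count as none) (it rises / it falls / no change)

The south run has lost 1.06 M of electrophile by 40.0 min against 1 M of nucleophile charged, so I count them one for one, with nucleophile as the limiting reagent there. In that one-step world balanced charges follow the step-growth law: the part reacted, p, at time t is t over t plus τ. The nearly balanced west run has 11% of its electrophile left at 40.0 min, which gives τ = 4.94 min: this is the balance time, the time at which a balanced charge stands half reacted. The west reading at 4.00 min gives a shorter 2.56 min, so that run slows, and I keep the last reading because it stands at the asked time.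

For Monday's flask I commit to p = 89.0%, or a shade less, since the west run held more nucleophile. For Sunday's flask, τ gives a rate constant k = 0.106 /M/min, which is one over τ and the charge. The excess Δ = 0.600 M multiplies the ratio of nucleophile to electrophile by exp(kΔt), and that gives p = 98.0%. So the part reacted rises by 9 percentage points, more than the margin of 5 points.

The forecast stands lower than my figures, at 87% (82% to 91%) for Monday's and 96% (91% to 99%) for Sunday's, with the trend it rises, and it says “conversion should land slightly below west”.

The flask gives 86.5% for Monday's and 96.3% for Sunday's, a change of 9.8 points: it rises.

    electrophile + nucleophile → acid set free + target (k = 0.00541 /M/s)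
    nucleophile + acid set free ⇌ protonated nucleophile, settled at all times (K = 455 /M)
    electrophile + target → side product (k = 0.00153 /M/s)
    target ⇌ isomer of the product (K = 2.00, k = 6.21 × 10⁻⁴ /s)

Monday's result puts its balance time at 6.22 min, longer than the west reading. Along Monday's flask the half-life of electrophile by the step that makes target goes from 2.4 min at 0.759 min to 190 min at 40.0 min, when free nucleophile stands at 0.597% of its charge. The neighbour is Monday's flask left until 1.5 h: Monday's balance time gives p = 93.5%, and that neighbour flask shows 93.1%.

Readings and results are calculated for an exercise.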